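In the closed, stirred flask we keep books on the nucleophile. We assume that each protic impurity spends one nucleophile, so electrophile and impurity together claim 0.300 M against a charge of 0.200 M, which makes the nucleophile the limiting reagent.

| flask | electrophile | nucleophile | free base | protic impurity | remark | time |
|---|---|---|---|---|---|---|
| amber | 0.20 M | 0.40 M | 0.60 M | 0.10 M | run made earlier |  |
| flask | 0.20 M | 0.200 M | 0.600 M | 0.100 M |  | 30 h |

amber run (percent of the electrophile charged)

| time / h | electrophile / % | product / % |
|---|---|---|
| 0.250 | 97.4 | 0.7 |
| 0.417 | 96.4 | 3.0 |
| 0.833 | 93.1 | 6.6 |
| 1.50 | 87.5 | 13.1 |
| 3.00 | 78.3 | 23.6 |

(scatter of a reading: 1 percentage point)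

- the analysis behind the earlier runs scatters by 1 percentage point, standard deviation
- the earlier runs do not show how much of nucleophile is bound; that part of a forecast is a guess

- part of the electrophile that has reacted at 30 h
- share of the unused nucleophile that is free and not bound as protonated nucleophile, at 30 h

The amber readings show the lost electrophile reappearing as product, with 78.3% left and 23.6% formed at 3.00 h, so we book one nucleophile per product. The first entry in our ledger is the impurity's claim of 0.100 M. That leaves 0.100 M, and protonated nucleophile and unused nucleophile come out of this remainder too. The books close when we divide the remainder by the electrophile charge: the nucleophile budget, the charged nucleophile minus the charged impurity, per charged electrophile, is 50.0%. Once the impurity has taken its full claim, the part of the electrophile reacted stays within this figure. Amber had a budget of 150%, so its readings could not show such a ceiling. The amber readings carry no impurity figure, so we cannot say how much of its claim is taken by 30 h; we hold the budget as a ceiling for the long run of this flask, not as a mark for 30 h.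

The forecast gave 54% reacted and 85% free, and it warned that “stronger binding would lower both figures”.

The flask gives 39.7% reacted and 53.8% free at 30 h.

    nucleophile + protic impurity → quenched reagent (k = 0.570 M⁻¹ h⁻¹)
    acid set free + free base ⇌ salt of the base, settled at all times (K = 130 M⁻¹)
    electrophile + nucleophile ⇌ acid set free + product (K = 0.206, k = 0.248 M⁻¹ h⁻¹)
    nucleophile + acid set free ⇌ protonated nucleophile, settled at all times (K = 1110 M⁻¹)

In this flask 31% of the protic impurity is left at 30.0 h, so the budget is not yet in force there; at 300 h, with 8.96% left, the reacted part is 48.1%, under the budget of 50.0%. In this flask the forward rate at which the electrophile uses nucleophile is 1.2 times that of the impurity at 6.44 h, and 1.7 times at 30.0 h. At 30.0 h, 0.0693 M of quenched reagent stands beside 0.0794 M of product in this flask. The neighbour charged with 0.050 M of electrophile has a budget of 200%, which is above its whole charge, so the ledger sets no ceiling there. The computed result for that neighbour is 55.8% reacted at 30 h.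

The earlier runs and the new flask were generated by integration from invented constants.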